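Dicitrinone I is traced back to a C2-symmetric, methylene-bridged bis-isochroman, and both pyran rings are then opened at C1, which leaves two identical 3-arylbutan-2-ol arms. The route rests on deriving these arms from (E)-but-2-en-2-yl groups: one two-directional hydroboration–oxidation with a pinene-derived monoalkylborane makes the C3–O2 and C4–H bonds of both halves and sets all four stereocentres. It exploits the identical (3R,4S) diad of oxygen-bearing C3 and methyl-bearing C4 (bonded to arene carbon C4a) in the isochroman ring and in the quinone-methide pyran ring. The precursor is a diarylmethane with four methyl ethers and two E trisubstituted alkenes.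

Key step: step 6

Remark 1: the quinone-methide ring is written as its 8-oxo-6-hydroxy tautomer; it is expected to equilibrate with the 6-oxo-8-hydroxy form, so no step has to choose between them.

Remark 2: the borane enantiomer is assigned by analogy with the usual sense of induction of monoisopinocampheylborane towards 1-arylcycloalkenes; should this substrate show the opposite sense, the reagent from (+)-α-pinene would be used with no other change.

Remark 3: ring positions are given in isochroman numbering (O2, C3 oxygen-bearing, C4 benzylic, C4a/C8a ring fusion, C5 methyl-bearing, C7 bridge-bearing).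

**Step 1**
Reactants: 1 1-bromo-3,5-dimethoxybenzene
Product: 3 2-bromo-4,6-dimethoxybenzaldehyde, via iminium chloride 2 (not isolated)
Conditions: POCl3, DMF, 0 °C → 80 °C; then H2O, 0 °C → rt
Reagents that add atoms: N,N-dimethylformamide, CN(C)C=O (formyl carbon); water, O (carbonyl oxygen)
Why: Vilsmeier–Haack formylation, in which the chloroiminium ion should attack the carbon para to one methoxy group and next to bromine in preference to the crowded carbon between the two methoxy groups, so that the future C5 methyl carbon sits ortho to the bromine (the minor 4-bromo-2,6-dimethoxy isomer is removed by crystallisation).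

**Step 2**
Reactants: 3 2-bromo-4,6-dimethoxybenzaldehyde
Product: 4 1-bromo-3,5-dimethoxy-2-methylbenzene
Conditions: Et3SiH (2.5 equiv), TFA, CH2Cl2, 0 °C → rt
Reagents that add atoms: none
Why: Ionic hydrogenation, in which the aldehyde is reduced through a benzylic cation stabilised by the ortho and para methoxy groups down to the methyl group, while the aryl bromide and the ethers are inert.

**Step 3**
Reactants: 4 1-bromo-3,5-dimethoxy-2-methylbenzene; 5 (E)-2-bromobut-2-ene
Product: 8 1-[(E)-but-2-en-2-yl]-3,5-dimethoxy-2-methylbenzene, via alkenyllithium 6 (not isolated), via alkenylzinc chloride 7 (not isolated)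
Conditions: 5, t-BuLi (2 equiv per 5), THF, −78 °C; ZnCl2, −78 °C → rt; then 4, Pd(OAc)2/SPhos (cat.), THF, 50 °C
Reagents that add atoms: none
Why: Negishi coupling, in which bromine–lithium exchange at −78 °C, transmetalation to zinc and the palladium cycle all proceed with retention of alkene geometry, so the aryl group ends up cis to the vinylic hydrogen (E); the coupling is placed before the metalation step so that no aryl bromide is present when butyllithium is used.

**Step 4**
Reactants: 8 1-[(E)-but-2-en-2-yl]-3,5-dimethoxy-2-methylbenzene (2 equiv); 9 ethyl formate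
Product: 12 bis{4-[(E)-but-2-en-2-yl]-2,6-dimethoxy-3-methylphenyl}methanol, via aryllithium 10 (not isolated), via aldehyde 11 (not isolated)
Conditions: n-BuLi (1.05 equiv), THF, 0 °C → rt; then HCO2Et (0.48 equiv), −78 °C → rt; H2O
Reagents that add atoms: none
Why: Directed ortho-metalation followed by double addition to a formate ester, in which n-BuLi should remove only the hydrogen flanked by both methoxy groups (no halogen is left to exchange) and two aryllithium units add to ethyl formate through the aldehyde, as is known for 2,6-dimethoxyphenyllithium.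

**Step 5**
Reactants: 12 bis{4-[(E)-but-2-en-2-yl]-2,6-dimethoxy-3-methylphenyl}methanol
Product: 13 bis{4-[(E)-but-2-en-2-yl]-2,6-dimethoxy-3-methylphenyl}methane
Conditions: Et3SiH (3 equiv), TFA (1.5–2 equiv), CH2Cl2, −40 → 0 °C, short reaction time
Reagents that add atoms: none
Why: Ionic deoxygenation of a diarylmethanol, in which the carbinol flanked by four ortho-methoxy groups should ionise with little acid at low temperature to a strongly stabilised diarylmethyl cation that takes hydride from the silane, while protonation of the twisted trisubstituted alkenes should be far slower, so their E geometry is kept.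

**Step 6**
Reactants: 13 bis{4-[(E)-but-2-en-2-yl]-2,6-dimethoxy-3-methylphenyl}methane
Product: 15 bis{4-[(2S,3R)-3-hydroxybutan-2-yl]-2,6-dimethoxy-3-methylphenyl}methane, via bis(alkylborane) 14 (not isolated)
Conditions: IpcBH2 (3 equiv) [from (IpcBH2)2·TMEDA of the (−)-α-pinene series, BF3·OEt2, THF, rt, filtered], THF, −25 °C; then 3 M NaOH, 30% H2O2, 0 °C → rt
Reagents that add atoms: hydrogen peroxide, OO
Why: Asymmetric hydroboration–oxidation: each B–H bond adds across one alkene through a four-centre syn transition state, with boron going to the less substituted, non-benzylic carbon (future C3) and hydrogen to the aryl-bearing carbon (future C4), and alkaline peroxide then replaces boron by oxygen with retention through a 1,2-shift of carbon from boron to oxygen. The closest known reaction is the hydroboration of 1-arylcycloalkenes and (E)-2-arylbut-2-enes with monoisopinocampheylborane, here run on two equivalent alkenes of one molecule. No ring is closed. In each arm the relative configuration of the two new centres follows from suprafacial addition to the E alkene (aryl cis to the vinylic hydrogen), which can only give the (2S,3R)/(2R,3S) pair, and the absolute configuration is chosen by the isopinocampheyl group on boron, the (−)-α-pinene series being expected to favour the face that leads to (2S,3R). The step needs regioselectivity, secured by the trisubstituted pattern with the aryl group on the carbon that receives hydrogen, and face selectivity at two remote, independent alkenes, which rests on the reagent alone. A single wrong-face addition gives the meso diastereomer and not the enantiomer, so removing that diastereomer (crystallisation or preparative HPLC, since the centres are remote) should raise the enantiomeric purity of the C2-symmetric diol above that of a single addition.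

**Step 7**
Reactants: 15 bis{4-[(2S,3R)-3-hydroxybutan-2-yl]-2,6-dimethoxy-3-methylphenyl}methane
Product: 16 bis{2,6-dihydroxy-4-[(2S,3R)-3-hydroxybutan-2-yl]-3-methylphenyl}methane
Conditions: NaSEt (16 equiv), DMF, 150 °C, argon; then degassed 1 M HCl
Reagents that add atoms: none
Why: Nucleophilic (SN2) demethylation of aryl methyl ethers by thiolate, in which ethanethiolate attacks the four O-methyl carbons while the secondary alcohols are present only as inert alkoxides and no stereocentre is touched; excess reagent and high temperature are planned because the second ether of each ring has to leave from a ring that already carries a phenoxide.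

**Step 8**
Reactants: 16 bis{2,6-dihydroxy-4-[(2S,3R)-3-hydroxybutan-2-yl]-3-methylphenyl}methane
Product: 18 bis[(3R,4S)-6,8-dihydroxy-3,4,5-trimethyl-3,4-dihydro-1H-isochromen-7-yl]methane, via mono-isochroman 17 (not isolated)
Conditions: CH2(OMe)2 (6 equiv), p-TsOH·H2O (0.2 equiv), MeCN (0.02 M), 40 °C, argon
Reagents that add atoms: dimethoxymethane, COCOC
Why: Twofold oxa-Pictet–Spengler cyclisation, in which acid turns the acetal into a methoxymethyl cation that links each secondary hydroxyl group to the only free ring carbon (ortho and para to the phenols) by 6-endo closure of the oxocarbenium ion, forming C1–O2 and C1–C8a of both pyran rings without breaking any bond at C3 or C4.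

**Step 9**
Reactants: 18 bis[(3R,4S)-6,8-dihydroxy-3,4,5-trimethyl-3,4-dihydro-1H-isochromen-7-yl]methane
Product: 19 dicitrinone I
Conditions: DDQ (0.95–1.0 equiv), 1,4-dioxane, 0 °C → rt; recovered 18 is recycled
Reagents that add atoms: none
Why: DDQ dehydrogenation of a phenolic benzyl ether, in which hydride is taken from C1–H (alpha to O2 and ortho/para to the two phenols) to give an oxocarbenium ion that loses the C8–OH proton and becomes the quinone methide (a vinylogous ester); one equivalent is used and, because 18 is C2-symmetric, either ring gives the same compound with C3 and C4 untouched.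

**Compound list**

1 | 1-bromo-3,5-dimethoxybenzene | COc1cc(Br)cc(OC)c1 | starting material
2 | N-[(2-bromo-4,6-dimethoxyphenyl)methylidene]-N-methylmethanaminium chloride | C[N+](C)=Cc1c(Br)cc(OC)cc1OC.[Cl-] | intermediate
3 | 2-bromo-4,6-dimethoxybenzaldehyde | O=Cc1c(Br)cc(OC)cc1OC | intermediate
4 | 1-bromo-3,5-dimethoxy-2-methylbenzene | Cc1c(Br)cc(OC)cc1OC | intermediate
5 | (E)-2-bromobut-2-ene | C/C=C(\C)Br | starting material
6 | (Z)-but-2-en-2-yllithium (methyl groups cis, as in 5) | C/C=C(\C)[Li] | intermediate
7 | (E)-but-2-en-2-ylzinc chloride (methyl groups cis) | C/C=C(\C)[Zn]Cl | intermediate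
8 | 1-[(E)-but-2-en-2-yl]-3,5-dimethoxy-2-methylbenzene | C/C=C(\C)c1cc(OC)cc(OC)c1C | intermediate
9 | ethyl formate | CCOC=O | starting material
10 | {4-[(E)-but-2-en-2-yl]-2,6-dimethoxy-3-methylphenyl}lithium | [Li]c1c(OC)cc(/C(C)=C/C)c(C)c1OC | intermediate
11 | 4-[(E)-but-2-en-2-yl]-2,6-dimethoxy-3-methylbenzaldehyde | O=Cc1c(OC)cc(/C(C)=C/C)c(C)c1OC | intermediate
12 | bis{4-[(E)-but-2-en-2-yl]-2,6-dimethoxy-3-methylphenyl}methanol | OC(c1c(OC)c(C)c(/C(C)=C/C)cc1OC)c1c(OC)c(C)c(/C(C)=C/C)cc1OC | intermediate
13 | bis{4-[(E)-but-2-en-2-yl]-2,6-dimethoxy-3-methylphenyl}methane | C(c1c(OC)c(C)c(/C(C)=C/C)cc1OC)c1c(OC)c(C)c(/C(C)=C/C)cc1OC | intermediate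
14 | bis{4-[3-(isopinocampheylboranyl)butan-2-yl]-2,6-dimethoxy-3-methylphenyl}methane (B–H borane; boron where 15 has OH, same spatial arrangement) | C(c1c(OC)c(C)c([C@H](C)[C@@H](C)B[C@H]2C[C@H]3C[C@@H]([C@@H]2C)C3(C)C)cc1OC)c1c(OC)c(C)c([C@H](C)[C@@H](C)B[C@H]2C[C@H]3C[C@@H]([C@@H]2C)C3(C)C)cc1OC | intermediate
15 | bis{4-[(2S,3R)-3-hydroxybutan-2-yl]-2,6-dimethoxy-3-methylphenyl}methane | C(c1c(OC)c(C)c([C@H](C)[C@@H](C)O)cc1OC)c1c(OC)c(C)c([C@H](C)[C@@H](C)O)cc1OC | intermediate
16 | bis{2,6-dihydroxy-4-[(2S,3R)-3-hydroxybutan-2-yl]-3-methylphenyl}methane | C(c1c(O)c(C)c([C@H](C)[C@@H](C)O)cc1O)c1c(O)c(C)c([C@H](C)[C@@H](C)O)cc1O | intermediate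
17 | (3R,4S)-7-({2,6-dihydroxy-4-[(2S,3R)-3-hydroxybutan-2-yl]-3-methylphenyl}methyl)-3,4,5-trimethyl-3,4-dihydro-1H-isochromene-6,8-diol | C(c1c(O)c(C)c2c(c1O)CO[C@H](C)[C@H]2C)c1c(O)c(C)c([C@H](C)[C@@H](C)O)cc1O | intermediate
18 | bis[(3R,4S)-6,8-dihydroxy-3,4,5-trimethyl-3,4-dihydro-1H-isochromen-7-yl]methane | C(c1c(O)c(C)c2c(c1O)CO[C@H](C)[C@H]2C)c1c(O)c(C)c2c(c1O)CO[C@H](C)[C@H]2C | intermediate
19 | dicitrinone I, (3R,4S)-7-{[(3R,4S)-6,8-dihydroxy-3,4,5-trimethyl-3,4-dihydro-1H-isochromen-7-yl]methyl}-6-hydroxy-3,4,5-trimethyl-3,4-dihydro-8H-isochromen-8-one | CC1=C2C(=CO[C@H](C)[C@H]2C)C(=O)C(Cc2c(O)c(C)c3c(c2O)CO[C@H](C)[C@H]3C)=C1O | target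

**Step count**

Total: 9 steps. Longest linear sequence: 9 steps, from 1 to 19.

**Steps most likely to fail**

Step 9. The oxidation may be unselective: the two rings are electronically insulated, so the second ring can be dehydrogenated about as readily as the first. Hydride may also be abstracted from the inter-ring methylene, and nucleophiles may add to the quinone methide that is formed. The fallback avoids any oxidant and sets out from 16. The acetal closure is run with one equivalent of dimethoxymethane and stopped at the mono-isochroman 17, which is isolated this time (16 and 18 are recovered). 17 is then treated with triethyl orthoformate and HCl in dioxane, the classical closure of the citrinin chromophore. The remaining free ring carbon is attacked at the formyl oxidation level and the side-chain hydroxyl closes the mixed acetal, (3R,4S)-7-{[(3R,4S)-1-ethoxy-6,8-dihydroxy-3,4,5-trimethyl-3,4-dihydro-1H-isochromen-7-yl]methyl}-3,4,5-trimethyl-3,4-dihydro-1H-isochromene-6,8-diol F1. F1 loses ethanol under the same conditions, and the route is rejoined at 19.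

Step 6. Face selection by the borane may be insufficient at one or both alkenes, addition to the hindered, ortho-methylated aryl alkenes may be slow, and the meso diastereomer may be hard to remove because the two arms are remote. The fallback sets out from 13 and replaces reagent control by enzymatic resolution. Hydroboration–oxidation with BH3·SMe2 (THF, 0 °C → rt; NaOH, H2O2) should give the syn-configured diol as a mixture of both C2 enantiomers and the meso form, bis[4-(3-hydroxybutan-2-yl)-2,6-dimethoxy-3-methylphenyl]methane F2. Lipase B from Candida antarctica with vinyl butanoate in MTBE is expected, by Kazlauskas' rule, to acylate only (R)-configured carbinols. Only the desired stereoisomer then becomes the diester, bis{4-[(2S,3R)-3-(butanoyloxy)butan-2-yl]-2,6-dimethoxy-3-methylphenyl}methane F3, which differs clearly in polarity from the monoester and the diol. Methanolysis of F3 (K2CO3, MeOH) returns to the route at 15.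

Step 7. Ether cleavage may stall, because the second methyl ether of each ring must leave from a ring that is already a phenoxide, and the electron-rich polyphenolate may degrade oxidatively at 150 °C. The fallback sets out from 15 and changes from nucleophilic to Lewis-acid dealkylation with the carbinols masked. Acetylation (Ac2O, pyridine, DMAP) gives bis{4-[(2S,3R)-3-acetoxybutan-2-yl]-2,6-dimethoxy-3-methylphenyl}methane F4. BBr3 (CH2Cl2, −78 → 0 °C) then cleaves the four aryl methyl ethers to bis{4-[(2S,3R)-3-acetoxybutan-2-yl]-2,6-dihydroxy-3-methylphenyl}methane F5, the acetates keeping the secondary carbinols from being converted into bromides. Methanolysis of F5 (K2CO3, MeOH, argon) returns to the route at 16.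

**Further compounds**

F1 | step 9 | (3R,4S)-7-{[(3R,4S)-1-ethoxy-6,8-dihydroxy-3,4,5-trimethyl-3,4-dihydro-1H-isochromen-7-yl]methyl}-3,4,5-trimethyl-3,4-dihydro-1H-isochromene-6,8-diol (both C1 epimers) | C(c1c(O)c(C)c2c(c1O)CO[C@H](C)[C@H]2C)c1c(O)c(C)c2c(c1O)C(OCC)O[C@H](C)[C@H]2C
F2 | step 6 | bis[4-(3-hydroxybutan-2-yl)-2,6-dimethoxy-3-methylphenyl]methane (each arm syn, mixture of both C2 enantiomers and the meso form) | C(c1c(OC)c(C)c(C(C)C(C)O)cc1OC)c1c(OC)c(C)c(C(C)C(C)O)cc1OC
F3 | step 6 | bis{4-[(2S,3R)-3-(butanoyloxy)butan-2-yl]-2,6-dimethoxy-3-methylphenyl}methane | C(c1c(OC)c(C)c([C@H](C)[C@@H](C)OC(=O)CCC)cc1OC)c1c(OC)c(C)c([C@H](C)[C@@H](C)OC(=O)CCC)cc1OC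
F4 | step 7 | bis{4-[(2S,3R)-3-acetoxybutan-2-yl]-2,6-dimethoxy-3-methylphenyl}methane | C(c1c(OC)c(C)c([C@H](C)[C@@H](C)OC(C)=O)cc1OC)c1c(OC)c(C)c([C@H](C)[C@@H](C)OC(C)=O)cc1OC
F5 | step 7 | bis{4-[(2S,3R)-3-acetoxybutan-2-yl]-2,6-dihydroxy-3-methylphenyl}methane | C(c1c(O)c(C)c([C@H](C)[C@@H](C)OC(C)=O)cc1O)c1c(O)c(C)c([C@H](C)[C@@H](C)OC(C)=O)cc1O
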